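**Plan**

- Labels: ring B = C1, O2, C3 (aryl), C4 (bears C4'H2OH), spiro C5; ring A = C5 to C10 (C7 OMe, C8 C=O); side chain on C1 = C1'H(OAr)–C1''H2OH.
- Retrosynthetic cuts, in order: the C9=C10 unsaturation and the C6=C7 enone (back to a C4'–O–C6 oxolane), O2–C3 (ring B), C1–C1' (glycolate aldol), then C5–C6 and C9–C10 together (intramolecular Diels–Alder), then the C5=C10 methylene and the C3–C4 aldol bond of a γ-lactone.
- Forward: ring B is made first as a lactone (C1 = carbonyl) from vanillin; ring A and a temporary oxolane (C4, C4', O, C6, C5) arise in one cycloaddition; the lactone is opened, the side chain is joined at C1, ring B is re-closed at O2–C3, and ring A is oxidised to the dienone last.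
- Enabling feature: the C4' hydroxymethyl group on C4 and C6 of ring A lie on the same face of ring B, so the C4' oxygen can carry the diene carbons C6 to C9 onto the C5=C10 methylene of the lactone; it returns as the free alcohol when the C6=C7 enone forms.
- Stereochemistry: C3 and C4 from an auxiliary-controlled syn aldol; C5 from C4 through the tether; C1 and C1' from an auxiliary-controlled syn glycolate aldol; C3 is re-formed trans to C4 when ring B re-closes.

Key step: step 10

Assumption: cycloadduct 20 is written with the oxolane cis-fused to ring A (H on C6 syn to C1); the C6 epimer would react alike and converges in step 19, where C6 becomes trigonal.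

**Route**

Step 1
Reactants: 1 vanillin
Product: 2 3-methoxy-4-(triisopropylsilyloxy)benzaldehyde
Conditions: iPr3SiCl, imidazole, DMF, rt
Reagents that add atoms: triisopropylsilyl chloride, CC(C)[Si](Cl)(C(C)C)C(C)C
Why: Silyl ether formation masks the phenol with a group that should tolerate LiOH/H2O2, amide bases, hydrides and mild acid and that leaves only with fluoride at the end.

Step 2
Reactants: 3 (S)-4-benzyloxazolidin-2-one; 4 methyl 4-chloro-4-oxobutanoate
Product: 5 methyl 4-[(4S)-4-benzyl-2-oxooxazolidin-3-yl]-4-oxobutanoate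
Conditions: n-BuLi, THF, −78 °C; then 4, −78 → 0 °C
Reagents that add atoms: none
Why: N-acylation of the lithiated oxazolidinone occurs at the acid chloride, which is far more electrophilic than the methyl ester.

Step 3
Reactants: 5 succinate imide; 2 silylated vanillin
Product: 7 (S)-4-benzyl-3-{(2S,3S)-2-[3-methoxy-4-(triisopropylsilyloxy)phenyl]-5-oxotetrahydrofuran-3-carbonyl}oxazolidin-2-one (trans lactone), via syn aldol adduct 6 (not isolated)
Conditions: Bu2BOTf, iPr2NEt, CH2Cl2, 0 °C; 2, −78 → 0 °C; pH 7 buffer, MeOH, H2O2; then PPTS (cat.), toluene, 60 °C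
Reagents that add atoms: none
Why: In this Evans syn aldol reaction the Z boron enolate of the imide adds through a closed chair transition state whose face is fixed by the (S)-benzyl auxiliary, which sets C4 and C3 (syn), and lactonisation of the new hydroxyl onto the methyl ester turns the syn relation into the trans ring substituents.

Step 4
Reactants: 7 lactone imide
Product: 9 (2S,3S)-2-[3-methoxy-4-(triisopropylsilyloxy)phenyl]-5-oxotetrahydrofuran-3-carboxylic acid, via peroxy acid 8 (not isolated)
Conditions: LiOH, H2O2, THF/H2O, 0 °C; Na2SO3 aq.; HCl to pH 2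
Reagents that add atoms: hydrogen peroxide, OO
Why: Hydroperoxide attacks the exocyclic imide carbonyl selectively (auxiliary cleavage), sulfite reduces the peracid and acidification re-closes any opened lactone, so no stereocentre is changed.

Step 5
Reactants: 9 paraconic acid
Product: 10 (4R,5S)-4-(hydroxymethyl)-5-[3-methoxy-4-(triisopropylsilyloxy)phenyl]dihydrofuran-2(3H)-one
Conditions: BH3·SMe2, THF, 0 °C → rt; MeOH
Reagents that add atoms: none
Why: Borane reduces the carboxylic acid through its acyloxyborane much faster than the lactone (chemoselective acid reduction), and the non-basic medium should prevent migration of the lactone to the new C4' hydroxyl.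

Step 6
Reactants: 10 hydroxymethyl lactone
Product: 13 (4R,5S)-4-(hydroxymethyl)-5-[3-methoxy-4-(triisopropylsilyloxy)phenyl]-3-methylidenedihydrofuran-2(3H)-one, via Mannich base 11 (not isolated), via trimethylammonium iodide 12 (not isolated)
Conditions: LiN(iPr)2 (2.2 equiv), THF, −78 °C; [Me2N=CH2]I, −78 → −20 °C; NH4Cl aq.; then MeI, CH2Cl2/MeOH, rt; then NaHCO3 aq., CH2Cl2
Reagents that add atoms: dimethylmethyleneiminium iodide, C=[N+](C)C.[I-]
Why: The lactone enolate, formed after the alkoxide, is aminomethylated (Mannich reaction), and quaternisation followed by base-induced elimination of trimethylamine installs the exocyclic C5=C10 methylene, which removes the unselective C5 centre of 11.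

Step 7
Reactants: 14 methoxyacetone; 15 methyl formate
Product: 17 (Z)-3,4-dimethoxybut-3-en-2-one, via sodium formyl enolate 16 (not isolated)
Conditions: NaOMe, Et2O, 0 °C → rt; then Me2SO4, DMF, 0 °C → rt
Reagents that add atoms: dimethyl sulfate, COS(=O)(=O)OC
Why: Crossed Claisen formylation at the methylene between carbonyl and methoxy gives the stabilised β-keto aldehyde enolate, and O-methylation at the formyl oxygen gives the vinylogous ester, expected as the isomer with the β-methoxy group trans to acetyl.

Step 8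
Reactants: 13 methylene lactone alcohol; 17 dimethoxybutenone (excess)
Product: 18 (4R,5S)-4-({[(1Z)-2-methoxy-3-oxobut-1-en-1-yl]oxy}methyl)-5-[3-methoxy-4-(triisopropylsilyloxy)phenyl]-3-methylidenedihydrofuran-2(3H)-one
Conditions: PPTS (cat.), toluene, 60 °C, reduced pressure (removal of MeOH)
Reagents that add atoms: none
Why: Acid-catalysed addition–elimination at the β-carbon of the vinylogous ester (transetherification) exchanges methoxy for the C4' oxygen, removal of methanol drives it, and equilibration should keep the ether oxygen trans to acetyl.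

Step 9
Reactants: 18 vinylogous ester
Product: 19 (4R,5S)-4-({[(1Z)-3-(tert-butyldimethylsilyloxy)-2-methoxybuta-1,3-dien-1-yl]oxy}methyl)-5-[3-methoxy-4-(triisopropylsilyloxy)phenyl]-3-methylidenedihydrofuran-2(3H)-one
Conditions: tBuMe2SiOTf, Et3N, CH2Cl2, −78 → 0 °C; filtration through Et3N-deactivated silica
Reagents that add atoms: tert-butyldimethylsilyl triflate, CC(C)(C)[Si](C)(C)OS(=O)(=O)C(F)(F)F
Why: Soft enolisation of the methyl ketone with silyl triflate and amine (silyl enol ether formation) gives the 2-silyloxy diene, while the methylene lactone has no enolisable α-hydrogen and stays untouched.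

Step 10
Reactants: 19 dienyl ether of the methylene lactone
Product: 20 tricyclic spirolactone (3S,4R; lactone ring B with C1 as carbonyl; ring A as its C7=C8 tert-butyldimethylsilyl enol ether; oxolane C4–C4'–O–C6–C5 cis-fused to both rings, C6 on the C4' face)
Conditions: toluene (0.005 M), BHT, 100 °C, base-washed sealed vessel
Reagents that add atoms: none
Why: On heating, the electron-rich diene (C6=C7–C8=C9) and the electron-poor exocyclic alkene C5=C10 combine in a concerted, asynchronous [4+2] cycloaddition; the closest known reaction type is the type 1 intramolecular Diels–Alder reaction of 1-alkoxy-3-silyloxybutadienes with acrylate-type dienophiles such as α-methylene lactones. Ring A (C5 to C10) closes by the cycloaddition itself through the new C5–C6 and C9–C10 bonds, and the oxolane (C4, C4', O, C6, C5) closes as the tether ring of a nona-1,6,8-triene array. The C5 stereocentre is controlled by C4: the three-atom tether can span only a cis-fused bicyclo[3.3.0] junction with the lactone, so C6 is delivered to the face of C5=C10 that carries C4', opposite to the C3 aryl group. The C6 stereocentre follows from the diene geometry (tether oxygen trans to C8) and from the orientation of the tether in the transition state; it is written cis-fused and is lost in step 19. The step needs regioselectivity (nucleophilic C9 to the β-carbon C10, C6 to C5), secured by the donor pattern of the diene, the lactone carbonyl and the tether length; facial selectivity at C5, secured by the tether; and cyclisation ahead of dimerisation, secured by high dilution.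

Step 11
Reactants: 20 cycloadduct
Product: 21 ring-opened N-methoxy-N-methylamide at C1 with free C3 hydroxyl (3S,4R; enol ether and oxolane unchanged)
Conditions: MeNH(OMe)·HCl, iPrMgCl, THF, −20 → 0 °C
Reagents that add atoms: N,O-dimethylhydroxylamine hydrochloride, CNOC.Cl
Why: The chloromagnesium amide opens the γ-lactone by aminolysis under non-acidic conditions that the β-alkoxy silyl enol ether should tolerate, and no stereocentre is involved.

Step 12
Reactants: 21 hydroxy amide
Product: 22 C3 triethylsilyl ether of 21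
Conditions: Et3SiCl, imidazole, DMAP (cat.), DMF, 0 °C → rt
Reagents that add atoms: triethylsilyl chloride, CC[Si](Cl)(CC)CC
Why: Silyl ether formation at the benzylic alcohol blocks relactonisation and places an acid-labile group on the oxygen that is to leave from C3 in step 19.

Step 13
Reactants: 22 silylated amide
Product: 23 C1 aldehyde on quaternary C5 (C3 OSiEt3; enol ether and oxolane unchanged)
Conditions: iBu2AlH, THF, −78 °C; potassium sodium tartrate aq.
Reagents that add atoms: none
Why: Hydride addition to the N-methoxy-N-methylamide gives a chelated tetrahedral aluminium intermediate that releases the aldehyde only on work-up (partial amide reduction), so over-reduction should not occur.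

Step 14
Reactants: 24 methyl 3-(4-hydroxy-3-methoxyphenyl)propanoate; 25 tert-butyl bromoacetate
Product: 26 methyl 3-{4-[2-(tert-butoxy)-2-oxoethoxy]-3-methoxyphenyl}propanoate
Conditions: K2CO3, acetone, reflux
Reagents that add atoms: none
Why: In this Williamson ether synthesis the phenoxide displaces bromide from the α-bromo ester.

Step 15
Reactants: 26 tert-butyl ester
Product: 27 2-[4-(3-methoxy-3-oxopropyl)-2-methoxyphenoxy]acetic acid
Conditions: CF3CO2H, CH2Cl2, rt
Reagents that add atoms: none
Why: Acidolysis through the tert-butyl cation cleaves only the tert-butyl ester and leaves the methyl ester and the aryl ether intact.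

Step 16
Reactants: 27 aryloxyacetic acid; 28 (R)-4-benzyloxazolidin-2-one
Product: 30 methyl 3-(4-{2-[(4R)-4-benzyl-2-oxooxazolidin-3-yl]-2-oxoethoxy}-3-methoxyphenyl)propanoate, via mixed pivalic anhydride 29 (not isolated)
Conditions: tBuCOCl, Et3N, THF, −20 °C; then 28, LiCl, −20 °C → rt
Reagents that add atoms: none
Why: N-acylation of the oxazolidinone by the mixed anhydride, promoted by LiCl and Et3N, takes place at the less hindered aryloxyacetyl carbonyl.

Step 17
Reactants: 23 aldehyde; 30 aryloxyacetyl imide
Product: 31 syn aldol adduct (C1 S hydroxyl, C1' aryloxy, (2R,3S) in the acyl chain; imide and side-chain methyl ester retained)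
Conditions: Bu2BOTf, Et3N, CH2Cl2, −78 → 0 °C; 23, −78 → 0 °C; pH 7 buffer, MeOH
Reagents that add atoms: none
Why: In this Evans syn glycolate aldol reaction the Z boron enolate adds through a closed chair transition state in which the (R)-benzyl auxiliary fixes the enolate face, which sets C1 and C1' together in the syn (threo) relation of the target and should override the weak bias of the α-quaternary aldehyde.

Step 18
Reactants: 31 aldol adduct
Product: 32 triol (C1 OH, C1'' OH, arylpropanol OH; C3 OSiEt3; enol ether and oxolane unchanged)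
Conditions: LiBH4, MeOH (additive), THF, 0 °C → rt
Reagents that add atoms: none
Why: LiBH4 cleaves the imide reductively to the C1'' primary alcohol and reduces the side-chain methyl ester to the propanol (imide and ester reduction), while the silyl ethers and the enol ether are inert to hydride.

Step 19
Reactants: 32 triol
Product: 33 ring B tetrahydrofuran with ring A as 2-methoxycyclohex-2-enone (1S,3S,4R, side chain 1'S; free C4', C1'' and propanol hydroxyls; phenol as triisopropylsilyl ether)
Conditions: TsOH·H2O (0.3 equiv), CH2Cl2, 0 °C → rt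
Reagents that add atoms: none
Why: The acid triggers two known ionisations: the β-alkoxy silyl enol ether collapses by vinylogous loss of the C6 oxygen to the 2-methoxy enone (as cycloadducts of 1-alkoxy-3-silyloxydienes do), which frees the C4' alcohol, and the electron-rich benzylic C3–O silyl ether gives a cation that the C1 hydroxyl captures (SN1 cycloetherification, five-membered ring), with the aryl group at C3 ending trans to the C4 hydroxymethyl group because that face is less hindered and the ionisation is reversible.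

Step 20
Reactants: 33 enone triol
Product: 35 tris(trimethylsilyl) ether of the O-triisopropylsilyl dienone, via silyl dienol ether 34 (not isolated)
Conditions: Me3SiOTf, Et3N, CH2Cl2, 0 °C; solvent exchange; Pd(OAc)2, MeCN, rt
Reagents that add atoms: trimethylsilyl triflate, C[Si](C)(C)OS(=O)(=O)C(F)(F)F
Why: Enolisation can take place only at C9 because C5 is quaternary, the three hydroxyls are silylated in passing, and divalent palladium converts the silyl dienol ether into the C9=C10 enone by β-hydride elimination (Saegusa–Ito oxidation), which gives the cross-conjugated dienone.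

Step 21
Reactants: 35 silylated dienone
Product: 36 CNP0252711.1 (target)
Conditions: Bu4NF, AcOH, THF, 0 °C → rt
Reagents that add atoms: none
Why: Buffered fluoride cleaves the aryl triisopropylsilyl ether and the three trimethylsilyl ethers (desilylation) and avoids both acid, which could cleave C1–C5 with aromatisation of ring A, and free alkoxide, which could add back to C6.

**Compound list**

1 | vanillin | COc1cc(C=O)ccc1O | starting material
2 | 3-methoxy-4-(triisopropylsilyloxy)benzaldehyde | COc1cc(C=O)ccc1O[Si](C(C)C)(C(C)C)C(C)C | intermediate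
3 | (S)-4-benzyloxazolidin-2-one | O=C1N[C@@H](Cc2ccccc2)CO1 | starting material
4 | methyl 4-chloro-4-oxobutanoate | COC(=O)CCC(Cl)=O | starting material
5 | methyl 4-[(4S)-4-benzyl-2-oxooxazolidin-3-yl]-4-oxobutanoate | COC(=O)CCC(=O)N1[C@@H](Cc2ccccc2)COC1=O | intermediate
6 | syn aldol adduct, methyl (3S,4S)-3-[(4S)-4-benzyl-2-oxooxazolidine-3-carbonyl]-4-hydroxy-4-[3-methoxy-4-(triisopropylsilyloxy)phenyl]butanoate | COC(=O)C[C@H](C(=O)N1[C@@H](Cc2ccccc2)COC1=O)[C@H](O)c1ccc(O[Si](C(C)C)(C(C)C)C(C)C)c(OC)c1 | intermediate (not isolated)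
7 | (S)-4-benzyl-3-{(2S,3S)-2-[3-methoxy-4-(triisopropylsilyloxy)phenyl]-5-oxotetrahydrofuran-3-carbonyl}oxazolidin-2-one | O=C1C[C@H](C(=O)N2[C@@H](Cc3ccccc3)COC2=O)[C@@H](c2ccc(O[Si](C(C)C)(C(C)C)C(C)C)c(OC)c2)O1 | intermediate
8 | (2S,3S)-2-[3-methoxy-4-(triisopropylsilyloxy)phenyl]-5-oxotetrahydrofuran-3-carboperoxoic acid | O=C1C[C@H](C(=O)OO)[C@@H](c2ccc(O[Si](C(C)C)(C(C)C)C(C)C)c(OC)c2)O1 | intermediate (not isolated)
9 | (2S,3S)-2-[3-methoxy-4-(triisopropylsilyloxy)phenyl]-5-oxotetrahydrofuran-3-carboxylic acid | O=C1C[C@H](C(=O)O)[C@@H](c2ccc(O[Si](C(C)C)(C(C)C)C(C)C)c(OC)c2)O1 | intermediate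
10 | (4R,5S)-4-(hydroxymethyl)-5-[3-methoxy-4-(triisopropylsilyloxy)phenyl]dihydrofuran-2(3H)-one | O=C1C[C@H](CO)[C@@H](c2ccc(O[Si](C(C)C)(C(C)C)C(C)C)c(OC)c2)O1 | intermediate
11 | Mannich base, (4R,5S)-3-[(dimethylamino)methyl]-4-(hydroxymethyl)-5-[3-methoxy-4-(triisopropylsilyloxy)phenyl]dihydrofuran-2(3H)-one (C3 epimers) | O=C1C(CN(C)C)[C@H](CO)[C@@H](c2ccc(O[Si](C(C)C)(C(C)C)C(C)C)c(OC)c2)O1 | intermediate (not isolated)
12 | trimethylammonium iodide of 11 | O=C1C(C[N+](C)(C)C)[C@H](CO)[C@@H](c2ccc(O[Si](C(C)C)(C(C)C)C(C)C)c(OC)c2)O1.[I-] | intermediate (not isolated)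
13 | (4R,5S)-4-(hydroxymethyl)-5-[3-methoxy-4-(triisopropylsilyloxy)phenyl]-3-methylidenedihydrofuran-2(3H)-one | C=C1[C@H](CO)[C@@H](c2ccc(O[Si](C(C)C)(C(C)C)C(C)C)c(OC)c2)OC1=O | intermediate
14 | methoxyacetone | COCC(C)=O | starting material
15 | methyl formate | COC=O | starting material
16 | sodium 2-methoxy-3-oxobut-1-en-1-olate | CC(=O)C(OC)=C[O-].[Na+] | intermediate (not isolated)
17 | (Z)-3,4-dimethoxybut-3-en-2-one | CO/C=C(OC)/C(C)=O | intermediate
18 | (4R,5S)-4-({[(1Z)-2-methoxy-3-oxobut-1-en-1-yl]oxy}methyl)-5-[3-methoxy-4-(triisopropylsilyloxy)phenyl]-3-methylidenedihydrofuran-2(3H)-one | C=C1[C@H](CO/C=C(OC)/C(C)=O)[C@@H](c2ccc(O[Si](C(C)C)(C(C)C)C(C)C)c(OC)c2)OC1=O | intermediate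
19 | (4R,5S)-4-({[(1Z)-3-(tert-butyldimethylsilyloxy)-2-methoxybuta-1,3-dien-1-yl]oxy}methyl)-5-[3-methoxy-4-(triisopropylsilyloxy)phenyl]-3-methylidenedihydrofuran-2(3H)-one | C=C1[C@H](CO/C=C(OC)/C(=C)O[Si](C)(C)C(C)(C)C)[C@@H](c2ccc(O[Si](C(C)C)(C(C)C)C(C)C)c(OC)c2)OC1=O | intermediate
20 | cycloadduct: tricyclic spirolactone, ring A as C7=C8 tert-butyldimethylsilyl enol ether, oxolane C4–C4'–O–C6–C5, 3S-aryl trans to C4 | COC1=C(O[Si](C)(C)C(C)(C)C)CC[C@@]23[C@@H]1OC[C@@H]2[C@@H](c1ccc(O[Si](C(C)C)(C(C)C)C(C)C)c(OC)c1)OC3=O | intermediate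
21 | C1 N-methoxy-N-methylamide with free C3 hydroxyl (lactone of 20 opened) | COC1=C(O[Si](C)(C)C(C)(C)C)CC[C@@]2(C(=O)N(C)OC)[C@@H]1OC[C@@H]2[C@H](O)c1ccc(O[Si](C(C)C)(C(C)C)C(C)C)c(OC)c1 | intermediate
22 | C3 triethylsilyl ether of 21 | COC1=C(O[Si](C)(C)C(C)(C)C)CC[C@@]2(C(=O)N(C)OC)[C@@H]1OC[C@@H]2[C@H](O[Si](CC)(CC)CC)c1ccc(O[Si](C(C)C)(C(C)C)C(C)C)c(OC)c1 | intermediate
23 | C1 aldehyde (C3 OSiEt3, enol ether and oxolane as in 20) | COC1=C(O[Si](C)(C)C(C)(C)C)CC[C@@]2(C=O)[C@@H]1OC[C@@H]2[C@H](O[Si](CC)(CC)CC)c1ccc(O[Si](C(C)C)(C(C)C)C(C)C)c(OC)c1 | intermediate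
24 | methyl 3-(4-hydroxy-3-methoxyphenyl)propanoate | COC(=O)CCc1ccc(O)c(OC)c1 | starting material
25 | tert-butyl bromoacetate | CC(C)(C)OC(=O)CBr | starting material
26 | methyl 3-{4-[2-(tert-butoxy)-2-oxoethoxy]-3-methoxyphenyl}propanoate | COC(=O)CCc1ccc(OCC(=O)OC(C)(C)C)c(OC)c1 | intermediate
27 | 2-[4-(3-methoxy-3-oxopropyl)-2-methoxyphenoxy]acetic acid | COC(=O)CCc1ccc(OCC(=O)O)c(OC)c1 | intermediate
28 | (R)-4-benzyloxazolidin-2-one | O=C1N[C@H](Cc2ccccc2)CO1 | starting material
29 | mixed anhydride of 27 with pivalic acid | COC(=O)CCc1ccc(OCC(=O)OC(=O)C(C)(C)C)c(OC)c1 | intermediate (not isolated)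
30 | methyl 3-(4-{2-[(4R)-4-benzyl-2-oxooxazolidin-3-yl]-2-oxoethoxy}-3-methoxyphenyl)propanoate | COC(=O)CCc1ccc(OCC(=O)N2[C@H](Cc3ccccc3)COC2=O)c(OC)c1 | intermediate
31 | syn aldol adduct at C1 ((2R,3S)-2-aryloxy-3-hydroxy acyl oxazolidinone on C5) | COC1=C(O[Si](C)(C)C(C)(C)C)CC[C@@]2([C@H](O)[C@@H](Oc3ccc(CCC(=O)OC)cc3OC)C(=O)N3[C@H](Cc4ccccc4)COC3=O)[C@@H]1OC[C@@H]2[C@H](O[Si](CC)(CC)CC)c1ccc(O[Si](C(C)C)(C(C)C)C(C)C)c(OC)c1 | intermediate
32 | triol from 31 (C1 OH, C1'' OH, arylpropanol OH) | COC1=C(O[Si](C)(C)C(C)(C)C)CC[C@@]2([C@H](O)[C@@H](Oc3ccc(CCCO)cc3OC)CO)[C@@H]1OC[C@@H]2[C@H](O[Si](CC)(CC)CC)c1ccc(O[Si](C(C)C)(C(C)C)C(C)C)c(OC)c1 | intermediate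
33 | 9,10-dihydro derivative of the target with the phenol as triisopropylsilyl ether (ring B closed, ring A 2-methoxycyclohex-2-enone) | COC1=C[C@]2(CCC1=O)[C@H](CO)[C@@H](c1ccc(O[Si](C(C)C)(C(C)C)C(C)C)c(OC)c1)O[C@@H]2[C@H](CO)Oc1ccc(CCCO)cc1OC | intermediate
34 | C8 trimethylsilyl dienol ether of 33 with three O-trimethylsilyl groups | COC1=C[C@]2(CC=C1O[Si](C)(C)C)[C@H](CO[Si](C)(C)C)[C@@H](c1ccc(O[Si](C(C)C)(C(C)C)C(C)C)c(OC)c1)O[C@@H]2[C@H](CO[Si](C)(C)C)Oc1ccc(CCCO[Si](C)(C)C)cc1OC | intermediate (not isolated)
35 | target with the phenol as triisopropylsilyl ether and the three alcohols as trimethylsilyl ethers | COC1=C[C@]2(C=CC1=O)[C@H](CO[Si](C)(C)C)[C@@H](c1ccc(O[Si](C(C)C)(C(C)C)C(C)C)c(OC)c1)O[C@@H]2[C@H](CO[Si](C)(C)C)Oc1ccc(CCCO[Si](C)(C)C)cc1OC | intermediate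
36 | CNP0252711.1: (1S,3S,4R)-3-(4-hydroxy-3-methoxyphenyl)-4-(hydroxymethyl)-1-{(1S)-2-hydroxy-1-[4-(3-hydroxypropyl)-2-methoxyphenoxy]ethyl}-7-methoxy-2-oxaspiro[4.5]deca-6,9-dien-8-one, C6 on the C4' face of ring B | COC1=C[C@]2(C=CC1=O)[C@H](CO)[C@@H](c1ccc(O)c(OC)c1)O[C@@H]2[C@H](CO)Oc1ccc(CCCO)cc1OC | target

**Count and risks**

Total step count: 21. Longest linear sequence: 16 steps (steps 1, 3 to 6, 8 to 13, 17 to 21).

Steps most likely to fail:

Step 10. The diene may lose its silyl group or polymerise before the short tether lets diene and dienophile stack. The same two bonds would then be made stepwise under anionic control. The fallback sets out from ketone 18. LiN(SiMe3)2 in THF at −78 °C should give the cross-conjugated lithium dienolate, which adds through C9 to the methylene carbon C10 (intramolecular Michael addition). The lactone enolate so formed closes onto C6 of the alkoxy enone (second Michael addition, with the same tether control of the C5 face). The resulting C7–C8 enolate is silylated in the cold with tBuMe2SiOTf, which comes back to the route at cycloadduct 20 without a new isolated compound.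

Step 19. Capture of the C3 cation may show poor facial selectivity, or hydroxyl groups may add back to C6 while the enol ether collapses. The two events would then be separated and both run without strong acid. The fallback sets out from triol 32. Bu4NF (THF, 0 °C → rt) removes the three silyl groups; the C8 enolate set free expels the C4' alkoxide (E1cB) and gives hexaol enone F1, which has a free para-hydroxybenzylic alcohol at C3. Such phenolic benzylic alcohols ionise through the para-quinone methide under nearly neutral conditions (AcOH cat., aqueous dioxane, 50 °C), and 1,6-addition of the C1 hydroxyl should close ring B to phenol enone F2 with the aryl group trans to C4. Silylation and dehydrogenation as in step 20 (Me3SiOTf, Et3N; then Pd(OAc)2, MeCN) would pass through pentakis(trimethylsilyl) dienol ether F3 to tetrakis(trimethylsilyl) dienone F4, and Bu4NF/AcOH comes back to the route at target 36.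

Step 11. The amide nucleophile may fail to open the lactone beside the quaternary C5, or the hydroxy amide may re-close before it is silylated. The carbonyl would then be taken down to the alcohol and brought back up. The fallback sets out from cycloadduct 20. LiBH4 (THF, 0 °C → rt) should give diol F5, and Et3SiCl, imidazole and DMAP should give bis(triethylsilyl) ether F6. Swern oxidation ((COCl)2, DMSO, Et3N, −78 → −30 °C) oxidises the primary triethylsilyl ether directly and leaves the secondary one, which comes back to the route at aldehyde 23.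

**Further compounds**

F0 | step 10 | none | none
F1 | step 19 | hexaol enone (ring B open, free phenol, C3 OH, C1 OH, ring A 2-methoxycyclohex-2-enone) | COC1=C[C@@](CCC1=O)([C@H](O)[C@@H](Oc2ccc(CCCO)cc2OC)CO)[C@H](CO)[C@H](O)c1ccc(O)c(OC)c1
F2 | step 19 | phenol enone (9,10-dihydro derivative of the target) | COC1=C[C@]2(CCC1=O)[C@H](CO)[C@@H](c1ccc(O)c(OC)c1)O[C@@H]2[C@H](CO)Oc1ccc(CCCO)cc1OC
F3 | step 19 | pentakis(trimethylsilyl) dienol ether of F2 | COC1=C[C@]2(CC=C1O[Si](C)(C)C)[C@H](CO[Si](C)(C)C)[C@@H](c1ccc(O[Si](C)(C)C)c(OC)c1)O[C@@H]2[C@H](CO[Si](C)(C)C)Oc1ccc(CCCO[Si](C)(C)C)cc1OC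
F4 | step 19 | tetrakis(trimethylsilyl) ether of the target | COC1=C[C@]2(C=CC1=O)[C@H](CO[Si](C)(C)C)[C@@H](c1ccc(O[Si](C)(C)C)c(OC)c1)O[C@@H]2[C@H](CO[Si](C)(C)C)Oc1ccc(CCCO[Si](C)(C)C)cc1OC
F5 | step 11 | diol from reduction of the lactone of 20 (C1 CH2OH, C3 OH) | COC1=C(O[Si](C)(C)C(C)(C)C)CC[C@@]2(CO)[C@@H]1OC[C@@H]2[C@H](O)c1ccc(O[Si](C(C)C)(C(C)C)C(C)C)c(OC)c1
F6 | step 11 | bis(triethylsilyl) ether of F5 | COC1=C(O[Si](C)(C)C(C)(C)C)CC[C@@]2(CO[Si](CC)(CC)CC)[C@@H]1OC[C@@H]2[C@H](O[Si](CC)(CC)CC)c1ccc(O[Si](C(C)C)(C(C)C)C(C)C)c(OC)c1
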